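The upper flavan unit is disconnected across ring C. Its phenolic oxygen O1 and benzylic carbon C4 sit ortho to each other on phloroglucinol ring A, and the O1–C2 and C3–C4 bonds flank C2–C3: the retron of an ortho-quinone methide/alkene [4+2] cycloaddition. In one operation a chiral Brønsted acid should join three components (the ring A salicylaldehyde, 2-ethoxyethanol and the Z-enol acetate carrying catechol ring B) into the epicatechin skeleton, closing ring C with cis C2/C3 and leaving an ionisable ether at C4. That ether later forges the 4β→8 bond to benzylated (−)-epigallocatechin gallate, assembled from chiral-pool (−)-epigallocatechin and tribenzylgallic acid; hydrogenolysis finishes.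

Key step: step 4

Assumption: 7 is drawn as its 3,4-trans (4S) ether because the acid can equilibrate this ionisable centre; the 4R epimer, should it form, is carried on equally, since step 8 ionises C4.

Step 1
Reactants: 1 3,4-bis(benzyloxy)benzaldehyde
Product: 2 1,2-bis(benzyloxy)-4-ethynylbenzene
Conditions: dimethyl (1-diazo-2-oxopropyl)phosphonate (1.3 equiv), K2CO3 (2 equiv), MeOH/THF, rt
Reagents that add atoms: dimethyl (1-diazo-2-oxopropyl)phosphonate, COP(=O)(OC)C(=[N+]=[N-])C(C)=O
Why: Seyferth–Gilbert homologation in its Ohira–Bestmann form should convert the non-enolisable aryl aldehyde into the terminal alkyne under mild base that leaves the benzyl ethers untouched.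

Step 2
Reactants: 2 1,2-bis(benzyloxy)-4-ethynylbenzene
Product: 3 (Z)-2-[3,4-bis(benzyloxy)phenyl]ethenyl acetate
Conditions: AcOH (1.5 equiv), Ru(η3-2-methylallyl)2(Ph2P(CH2)4PPh2) (2 mol %), toluene, 50 °C
Reagents that add atoms: acetic acid, CC(=O)O
Why: Ruthenium-catalysed anti-Markovnikov hydro-acyloxylation of a terminal alkyne runs through a ruthenium vinylidene and should place acetate and aryl cis, so the Z geometry that becomes the cis C2/C3 pair is set here.

Step 3
Reactants: 4 2,4,6-trihydroxybenzaldehyde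
Product: 5 2,4-bis(benzyloxy)-6-hydroxybenzaldehyde
Conditions: BnBr (2.05 equiv), K2CO3 (2.1 equiv), DMF, 0 °C to rt
Reagents that add atoms: benzyl bromide, BrCc1ccccc1
Why: Williamson etherification should stop at the dibenzyl ether because the last ortho hydroxyl is held in a hydrogen bond to the formyl group and is alkylated far more slowly.

Step 4
Reactants: 3 (Z)-2-[3,4-bis(benzyloxy)phenyl]ethenyl acetate (1.5 equiv); 5 2,4-bis(benzyloxy)-6-hydroxybenzaldehyde
Product: 7 (2R,3R,4S)-5,7-bis(benzyloxy)-2-[3,4-bis(benzyloxy)phenyl]-4-(2-ethoxyethoxy)chroman-3-yl acetate, via alkoxy-substituted o-quinone methide 6 (not isolated)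
Conditions: 2-ethoxyethanol (3 equiv), 3,3'-bis(2,4,6-triisopropylphenyl)-1,1'-binaphthyl-2,2'-diyl N-triflylphosphoramide (10 mol %), 5 Å MS, CH2Cl2, 0 °C to rt
Reagents that add atoms: 2-ethoxyethanol, CCOCCO
Why: The chiral acid should condense 5 with 2-ethoxyethanol (loss of water) to the alkoxy-substituted o-quinone methide 6, an electron-poor 1-oxadiene (O1=C8a–C4a=C4) that stays hydrogen-bonded to the catalyst, and 6 is trapped by the electron-rich alkene 3 in an inverse-electron-demand oxa-[4+2] cycloaddition in which C3–C4 forms slightly ahead of O1–C2. The closest known reactions are the acid-catalysed three-component chroman synthesis from salicylaldehydes, alcohols or orthoformates and styrenes, and the chiral Brønsted acid catalysed [4+2] cycloaddition of o-quinone methides with styrenes. Ring C is closed by this intermolecular hetero-Diels–Alder cycloaddition itself, both new bonds arising suprafacially on the alkene. C2 and C3 therefore inherit the Z geometry of 3 as a cis pair, their absolute (2R,3R) sense is set by the chiral acid (the antipode that gives this series is used), and C4, an acid-labile benzylic acetal-type centre, should settle as the pseudo-axial 3,4-trans (4S) ether and is erased in step 8 in any case. The step needs O1 to bond to the aryl-bearing carbon, which the para-benzyloxy group of ring B should secure by stabilising positive charge at C2 far better than the ester-deactivated acetoxy oxygen could at C3; it also needs the alkene to outcompete arene carbons and alcohol for 6, which the excess of 3 and the reversibility of acetal formation should secure.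

Step 5
Reactants: 7 (2R,3R,4S)-5,7-bis(benzyloxy)-2-[3,4-bis(benzyloxy)phenyl]-4-(2-ethoxyethoxy)chroman-3-yl acetate
Product: 8 (2R,3R,4S)-5,7-bis(benzyloxy)-2-[3,4-bis(benzyloxy)phenyl]-4-(2-ethoxyethoxy)chroman-3-ol
Conditions: K2CO3 (0.2 equiv), MeOH/THF, rt
Reagents that add atoms: none
Why: Base-catalysed transesterification (Zemplén-type methanolysis) should remove the secondary acetate while the base-stable C4 ether, the benzyl ethers and all stereocentres stay untouched.

Step 6
Reactants: 9 (−)-epigallocatechin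
Product: 10 (2R,3R)-5,7-bis(benzyloxy)-2-[3,4,5-tris(benzyloxy)phenyl]chroman-3-ol
Conditions: BnBr (5.5 equiv), K2CO3 (6 equiv), DMF, 0 °C to rt, argon
Reagents that add atoms: benzyl bromide, BrCc1ccccc1
Why: Williamson etherification with a carbonate base should alkylate only the five acidic phenols and leave the secondary C3 alcohol free, while the low temperature and the exclusion of oxygen should suppress C2 epimerisation and oxidation of the pyrogallol ring, so the (2R,3R) centres of the chiral-pool flavan are kept.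

Step 7
Reactants: 10 (2R,3R)-5,7-bis(benzyloxy)-2-[3,4,5-tris(benzyloxy)phenyl]chroman-3-ol; 11 3,4,5-tris(benzyloxy)benzoic acid (1.5 equiv)
Product: 12 (2R,3R)-5,7-bis(benzyloxy)-2-[3,4,5-tris(benzyloxy)phenyl]chroman-3-yl 3,4,5-tris(benzyloxy)benzoate
Conditions: N,N'-dicyclohexylcarbodiimide (DCC, 1.6 equiv), 4-(dimethylamino)pyridine (DMAP, 0.3 equiv), CH2Cl2, 0 °C to rt
Reagents that add atoms: none
Why: Steglich esterification should acylate the hindered axial C3 hydroxyl through the O-acylisourea and the acylpyridinium ion under neutral conditions; the C3–O bond of the alcohol is not broken, so C3 keeps its configuration and C2 is not exposed to base.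

Step 8
Reactants: 8 (2R,3R,4S)-5,7-bis(benzyloxy)-2-[3,4-bis(benzyloxy)phenyl]-4-(2-ethoxyethoxy)chroman-3-ol; 12 (2R,3R)-5,7-bis(benzyloxy)-2-[3,4,5-tris(benzyloxy)phenyl]chroman-3-yl 3,4,5-tris(benzyloxy)benzoate (4 equiv, excess recovered)
Product: 13 (2R,3R)-5,7-bis(benzyloxy)-8-[(2R,3R,4R)-5,7-bis(benzyloxy)-2-[3,4-bis(benzyloxy)phenyl]-3-hydroxychroman-4-yl]-2-[3,4,5-tris(benzyloxy)phenyl]chroman-3-yl 3,4,5-tris(benzyloxy)benzoate
Conditions: TMSOTf (0.2 equiv), CH2Cl2, −78 to −40 °C; then Et3N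
Reagents that add atoms: none
Why: Lewis-acid-mediated Friedel–Crafts alkylation (SN1 at C4) should let C8 of 12, the position known to react in benzylated flavan-3-ols, attack the ring-A-stabilised benzylic cation from the face opposite the cis C2-aryl and C3-hydroxyl groups, which sets the 3,4-trans (4β, 4R) centre, while the excess of 12 suppresses oligomerisation.

Step 9
Reactants: 13 (2R,3R)-5,7-bis(benzyloxy)-8-[(2R,3R,4R)-5,7-bis(benzyloxy)-2-[3,4-bis(benzyloxy)phenyl]-3-hydroxychroman-4-yl]-2-[3,4,5-tris(benzyloxy)phenyl]chroman-3-yl 3,4,5-tris(benzyloxy)benzoate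
Product: 14 (2R,3R)-8-[(2R,3R,4R)-2-(3,4-dihydroxyphenyl)-3,5,7-trihydroxychroman-4-yl]-5,7-dihydroxy-2-(3,4,5-trihydroxyphenyl)chroman-3-yl 3,4,5-trihydroxybenzoate
Conditions: H2 (1 atm), Pd(OH)2/C, THF/MeOH/H2O, rt
Reagents that add atoms: none
Why: Catalytic hydrogenolysis should cleave all twelve benzyl ethers while the aryl ester, the interflavan bond and all stereocentres are inert to these neutral conditions.

Compound list
1 | 3,4-bis(benzyloxy)benzaldehyde | O=Cc1ccc(OCc2ccccc2)c(OCc2ccccc2)c1 | starting material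
2 | 1,2-bis(benzyloxy)-4-ethynylbenzene | C#Cc1ccc(OCc2ccccc2)c(OCc2ccccc2)c1 | intermediate
3 | (Z)-2-[3,4-bis(benzyloxy)phenyl]ethenyl acetate | CC(=O)O/C=C\c1ccc(OCc2ccccc2)c(OCc2ccccc2)c1 | intermediate
4 | 2,4,6-trihydroxybenzaldehyde | O=Cc1c(O)cc(O)cc1O | starting material
5 | 2,4-bis(benzyloxy)-6-hydroxybenzaldehyde | O=Cc1c(O)cc(OCc2ccccc2)cc1OCc1ccccc1 | intermediate
6 | (6E)-3,5-bis(benzyloxy)-6-[(2-ethoxyethoxy)methylidene]cyclohexa-2,4-dien-1-one (alkoxy-substituted o-quinone methide) | CCOCCO/C=C1/C(=O)C=C(OCc2ccccc2)C=C1OCc1ccccc1 | intermediate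
7 | (2R,3R,4S)-5,7-bis(benzyloxy)-2-[3,4-bis(benzyloxy)phenyl]-4-(2-ethoxyethoxy)chroman-3-yl acetate | CCOCCO[C@H]1c2c(OCc3ccccc3)cc(OCc3ccccc3)cc2O[C@H](c2ccc(OCc3ccccc3)c(OCc3ccccc3)c2)[C@@H]1OC(C)=O | intermediate
8 | (2R,3R,4S)-5,7-bis(benzyloxy)-2-[3,4-bis(benzyloxy)phenyl]-4-(2-ethoxyethoxy)chroman-3-ol | CCOCCO[C@H]1c2c(OCc3ccccc3)cc(OCc3ccccc3)cc2O[C@H](c2ccc(OCc3ccccc3)c(OCc3ccccc3)c2)[C@@H]1O | intermediate
9 | (−)-epigallocatechin, (2R,3R)-2-(3,4,5-trihydroxyphenyl)chroman-3,5,7-triol | O[C@@H]1Cc2c(O)cc(O)cc2O[C@@H]1c1cc(O)c(O)c(O)c1 | starting material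
10 | (2R,3R)-5,7-bis(benzyloxy)-2-[3,4,5-tris(benzyloxy)phenyl]chroman-3-ol (penta-O-benzyl derivative of 9) | O[C@@H]1Cc2c(OCc3ccccc3)cc(OCc3ccccc3)cc2O[C@@H]1c1cc(OCc2ccccc2)c(OCc2ccccc2)c(OCc2ccccc2)c1 | intermediate
11 | 3,4,5-tris(benzyloxy)benzoic acid | O=C(O)c1cc(OCc2ccccc2)c(OCc2ccccc2)c(OCc2ccccc2)c1 | starting material
12 | (2R,3R)-5,7-bis(benzyloxy)-2-[3,4,5-tris(benzyloxy)phenyl]chroman-3-yl 3,4,5-tris(benzyloxy)benzoate (octa-O-benzyl (−)-epigallocatechin gallate) | O=C(O[C@@H]1Cc2c(OCc3ccccc3)cc(OCc3ccccc3)cc2O[C@@H]1c1cc(OCc2ccccc2)c(OCc2ccccc2)c(OCc2ccccc2)c1)c1cc(OCc2ccccc2)c(OCc2ccccc2)c(OCc2ccccc2)c1 | intermediate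
13 | (2R,3R)-5,7-bis(benzyloxy)-8-[(2R,3R,4R)-5,7-bis(benzyloxy)-2-[3,4-bis(benzyloxy)phenyl]-3-hydroxychroman-4-yl]-2-[3,4,5-tris(benzyloxy)phenyl]chroman-3-yl 3,4,5-tris(benzyloxy)benzoate (dodeca-O-benzyl 4β→8 dimer) | O=C(O[C@@H]1Cc2c(OCc3ccccc3)cc(OCc3ccccc3)c([C@H]3c4c(OCc5ccccc5)cc(OCc5ccccc5)cc4O[C@H](c4ccc(OCc5ccccc5)c(OCc5ccccc5)c4)[C@@H]3O)c2O[C@@H]1c1cc(OCc2ccccc2)c(OCc2ccccc2)c(OCc2ccccc2)c1)c1cc(OCc2ccccc2)c(OCc2ccccc2)c(OCc2ccccc2)c1 | intermediate
14 | (2R,3R)-8-[(2R,3R,4R)-2-(3,4-dihydroxyphenyl)-3,5,7-trihydroxychroman-4-yl]-5,7-dihydroxy-2-(3,4,5-trihydroxyphenyl)chroman-3-yl 3,4,5-trihydroxybenzoate, epicatechin-(4β→8)-epigallocatechin 3-O-gallate | O=C(O[C@@H]1Cc2c(O)cc(O)c([C@H]3c4c(O)cc(O)cc4O[C@H](c4ccc(O)c(O)c4)[C@@H]3O)c2O[C@@H]1c1cc(O)c(O)c(O)c1)c1cc(O)c(O)c(O)c1 | target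

Total step count: 9. Longest linear sequence: 6 steps (steps 1, 2, 4, 5, 8 and 9).

Steps most likely to fail

Step 4. The alkoxy-stabilised methide may be captured by alcohol or by electron-rich arene carbons faster than by the weakly nucleophilic enol acetate, and the acid may control the alkene face poorly on an alkoxy-bearing methide. The fallback sets out from 5 and comes back at 7. Reduction with NaBH4 (THF/MeOH, 0 °C) should give 3,5-bis(benzyloxy)-2-(hydroxymethyl)phenol F1. Its unsubstituted, more electrophilic o-quinone methide, released by the same chiral acid (of whichever handedness delivers 2R,3R here), should add 3 in a two-component [4+2] cycloaddition to give (2R,3R)-5,7-bis(benzyloxy)-2-[3,4-bis(benzyloxy)phenyl]chroman-3-yl acetate F2. Benzylic oxidation of F2 at C4 with DDQ in the presence of 2-ethoxyethanol (CH2Cl2, rt) should then give 7.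

Step 8. Over-alkylation is the danger: the product still carries a nucleophilic ring A in its upper unit and can capture a second cation, leading to oligomers, and 8 can condense with itself. The fallback sets out from 8 and comes back at 14. Bromination with NBS (CH2Cl2, −20 °C) should cap the reactive position and give (2R,3R,4S)-5,7-bis(benzyloxy)-2-[3,4-bis(benzyloxy)phenyl]-8-bromo-4-(2-ethoxyethoxy)chroman-3-ol F3. Coupling of F3 with 12 under TMSOTf should give the upper-unit 8-bromo derivative of 13 F4, in which the bromine sits at C8 of ring A of the upper unit and the 4β→8 geometry is unchanged. Hydrogenolysis of F4 (H2, Pd(OH)2/C, Et3N, THF/MeOH/H2O) should remove the bromine together with the benzyl groups and give 14.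

Step 2. Regio- or stereochemical leakage to the Markovnikov or the E enol ester, or Z-to-E isomerisation during purification, would destroy the cis C2/C3 relationship. The fallback sets out from 2 and comes back at 3. Rhodium-catalysed trans-hydroboration ([Rh(cod)Cl]2, P(iPr)3, Et3N, pinacolborane, cyclohexane, rt) should give 2-[(Z)-2-[3,4-bis(benzyloxy)phenyl]ethenyl]-4,4,5,5-tetramethyl-1,3,2-dioxaborolane F5. Treatment with KHF2 (MeOH/H2O) should give potassium (Z)-[2-[3,4-bis(benzyloxy)phenyl]ethenyl]trifluoroborate F6. Stereoretentive copper-catalysed oxidative coupling with acetic acid (CuBr, DMAP, 4 Å MS, O2, DMSO, 60 °C) should then give 3.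

Further compounds
F1 | step 4 | 3,5-bis(benzyloxy)-2-(hydroxymethyl)phenol | OCc1c(O)cc(OCc2ccccc2)cc1OCc1ccccc1
F2 | step 4 | (2R,3R)-5,7-bis(benzyloxy)-2-[3,4-bis(benzyloxy)phenyl]chroman-3-yl acetate | CC(=O)O[C@@H]1Cc2c(OCc3ccccc3)cc(OCc3ccccc3)cc2O[C@@H]1c1ccc(OCc2ccccc2)c(OCc2ccccc2)c1
F3 | step 8 | (2R,3R,4S)-5,7-bis(benzyloxy)-2-[3,4-bis(benzyloxy)phenyl]-8-bromo-4-(2-ethoxyethoxy)chroman-3-ol | CCOCCO[C@H]1c2c(OCc3ccccc3)cc(OCc3ccccc3)c(Br)c2O[C@H](c2ccc(OCc3ccccc3)c(OCc3ccccc3)c2)[C@@H]1O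
F4 | step 8 | upper-unit 8-bromo derivative of 13 (bromine at C8 of the upper flavan unit, 4β→8 linkage) | O=C(O[C@@H]1Cc2c(OCc3ccccc3)cc(OCc3ccccc3)c([C@H]3c4c(OCc5ccccc5)cc(OCc5ccccc5)c(Br)c4O[C@H](c4ccc(OCc5ccccc5)c(OCc5ccccc5)c4)[C@@H]3O)c2O[C@@H]1c1cc(OCc2ccccc2)c(OCc2ccccc2)c(OCc2ccccc2)c1)c1cc(OCc2ccccc2)c(OCc2ccccc2)c(OCc2ccccc2)c1
F5 | step 2 | 2-[(Z)-2-[3,4-bis(benzyloxy)phenyl]ethenyl]-4,4,5,5-tetramethyl-1,3,2-dioxaborolane | CC1(C)OB(/C=C\c2ccc(OCc3ccccc3)c(OCc3ccccc3)c2)OC1(C)C
F6 | step 2 | potassium (Z)-[2-[3,4-bis(benzyloxy)phenyl]ethenyl]trifluoroborate | [K+].F[B-](F)(F)/C=C\c1ccc(OCc2ccccc2)c(OCc2ccccc2)c1
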